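**Retrosynthetic overview**
1. Target 16 ⇐ bis-phenol 14 by ortho-formylation at C8 (last step) ⇐ desilylation ⇐ isoflavan 13 ⇐ removal of the C4 carbonyl (reduction, then ionic hydrogenation) from isoflavanone 11.
2. 11 ⇐ open-chain, achiral 2-diazo-1,2-diarylethanone 10 by an enantioselective dirhodium-carbenoid C–H insertion that makes the C2–C3 bond and the C3 stereocenter. Ring C (the pyran) is the only ring formed in the route; rings A and B are bought as benzenes.
3. Enabling feature: C2 is a methylene on the ring oxygen O1, i.e. a disguised aryl OCH3. On ring A, C8a–O1 and C5–OMe are mirror images across the C4a···C7 axis, so a 2,6-dimethoxyaryl ketone offers two equivalent OCH3 groups to a carbene at C3, which is benzylic to ring B and adjacent to C4 (carried as C=O, the acceptor).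
4. 10 ⇐ diazo transfer ⇐ deoxybenzoin 9 ⇐ Pd-catalysed alpha-arylation of acetophenone 8 (ring A) with bromide 6 (ring B); the 3'-prenyl group comes from an aromatic Claisen rearrangement of a 1,1-dimethylallyl ether.

Key step: step 8

Assumption: Rh2(S-PTAD)4 (PTAD = (1-adamantyl)(phthalimido)acetate) is written for the catalyst enantiomer that delivers the (3R) ketone 11; if the sense of induction proves opposite, Rh2(R-PTAD)4 takes its place and nothing else changes.

**Route**

Step 1
Reactants: 1 2-bromo-5-methoxyphenol; 2 3-chloro-3-methylbut-1-yne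
Product: 3 1-bromo-4-methoxy-2-[(2-methylbut-3-yn-2-yl)oxy]benzene
Conditions: CuCl2·2H2O (1 mol %), DBU, MeCN, 0 °C
Reagents that add atoms: none
Why: Copper-catalysed propargylic substitution (O-alkylation of the phenol through a copper acetylide/allenylidene) gives tertiary propargyl aryl ethers where plain alkylation fails.

Step 2
Reactants: 3 1-bromo-4-methoxy-2-[(2-methylbut-3-yn-2-yl)oxy]benzene
Product: 4 1-bromo-4-methoxy-2-[(2-methylbut-3-en-2-yl)oxy]benzene
Conditions: H2 (1 atm), Pd/CaCO3 poisoned with Pb(OAc)2, quinoline, EtOAc, rt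
Reagents that add atoms: none
Why: Lindlar semihydrogenation stops at the alkene and should leave the aryl bromide untouched.

Step 3
Reactants: 4 1-bromo-4-methoxy-2-[(2-methylbut-3-en-2-yl)oxy]benzene
Product: 5 6-bromo-3-methoxy-2-(3-methylbut-2-en-1-yl)phenol
Conditions: N,N-diethylaniline, 130 °C
Reagents that add atoms: none
Why: Aromatic Claisen rearrangement can end productively only at the one free ortho carbon (between O and OMe; the other ortho carbon bears Br) and delivers the linear prenyl group after tautomerization.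

Step 4
Reactants: 5 6-bromo-3-methoxy-2-(3-methylbut-2-en-1-yl)phenol
Product: 6 [6-bromo-3-methoxy-2-(3-methylbut-2-en-1-yl)phenoxy](tert-butyl)dimethylsilane
Conditions: TBSCl, imidazole, DMF, 40 °C
Reagents that add atoms: tert-butyl(chloro)dimethylsilane CC(C)(C)[Si](C)(C)Cl
Why: Standard silylation of a phenol; a silyl group is chosen because it places no C–H alpha to oxygen next to the later carbene carbon.

Step 5
Reactants: 7 1-(4-hydroxy-2,6-dimethoxyphenyl)ethan-1-one
Product: 8 1-{2,6-dimethoxy-4-[tri(propan-2-yl)silyloxy]phenyl}ethan-1-one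
Conditions: TIPSCl, imidazole, DMF, rt
Reagents that add atoms: chlorotri(propan-2-yl)silane CC(C)[Si](Cl)(C(C)C)C(C)C
Why: Standard silylation; the bulky silyl ether survives the base of steps 6 and 7 although it sits para to an acyl group.

Step 6
Reactants: 8 1-{2,6-dimethoxy-4-[tri(propan-2-yl)silyloxy]phenyl}ethan-1-one; 6 [6-bromo-3-methoxy-2-(3-methylbut-2-en-1-yl)phenoxy](tert-butyl)dimethylsilane
Product: 9 2-[2-(tert-butyldimethylsilyloxy)-4-methoxy-3-(3-methylbut-2-en-1-yl)phenyl]-1-{2,6-dimethoxy-4-[tri(propan-2-yl)silyloxy]phenyl}ethan-1-one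
Conditions: Pd2(dba)3 (2 mol %), XPhos (8 mol %), K3PO4, toluene, 90 °C
Reagents that add atoms: none
Why: Buchwald–Hartwig-type ketone alpha-arylation (oxidative addition of 6 to zerovalent palladium, enolate binding, reductive elimination); the bulky biaryl phosphine and the weak base should favour monoarylation of the methyl ketone and spare the silyl ethers.

Step 7
Reactants: 9 the deoxybenzoin from step 6
Product: 10 2-[2-(tert-butyldimethylsilyloxy)-4-methoxy-3-(3-methylbut-2-en-1-yl)phenyl]-2-diazo-1-{2,6-dimethoxy-4-[tri(propan-2-yl)silyloxy]phenyl}ethan-1-one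
Conditions: 4-acetamidobenzenesulfonyl azide, DBU, MeCN, 0 °C to rt
Reagents that add atoms: 4-acetamidobenzenesulfonyl azide CC(=O)Nc1ccc(cc1)S(=O)(=O)N=[N+]=[N-]
Why: Regitz diazo transfer; the CH2 group is both benzylic and alpha to the ketone and is acidic enough for DBU.

Step 8
Reactants: 10 the diazo ketone from step 7
Product: 11 (3R)-3-[2-(tert-butyldimethylsilyloxy)-4-methoxy-3-(3-methylbut-2-en-1-yl)phenyl]-5-methoxy-7-[tri(propan-2-yl)silyloxy]-2,3-dihydro-4H-chromen-4-one
Conditions: Rh2(S-PTAD)4 (1 mol %), CH2Cl2, 4 Å molecular sieves, 0 °C to rt, slow addition of 10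
Reagents that add atoms: none
Why: The dirhodium tetracarboxylate expels N2 from 10 to give an electrophilic donor/acceptor carbenoid at C3 (ring B as donor, the aroyl group as acceptor), which inserts by a concerted, asynchronous hydride-transfer/C–C bond-forming event into a C–H bond of an ortho OCH3 group, making C2–C3. The closest known reaction type is the dirhodium-carboxylate-catalysed intramolecular C–H insertion of ortho-alkoxyaryl alpha-diazo ketones to chroman-4-ones, together with enantioselective insertions of aryl-substituted donor/acceptor carbenoids into methyl ether C–H bonds. Ring C closes through a six-centre (1,6) insertion geometry C3–C4–C4a–C8a–O1–C2; the 1,5 position is the ether oxygen, so no five-membered C–H insertion can compete, and the carbene carbon has no beta hydrogen, so no 1,2-hydride shift is possible. The new stereocenter C3 is the carbene carbon itself, and its configuration is fixed by the chiral phthalimido-carboxylate ligands, which decide the enantiotopic face of the Rh=C unit that receives the C–H bond. The step needs chemoselectivity for the OCH3 C–H bonds and site selectivity between the two methoxy groups of ring A: the first is secured by silyl protection of both phenols (no other C–H alpha to oxygen within reach, Si-bound methyl groups are electronically unactivated, and the 4'-OMe and prenyl groups cannot reach the carbenoid within the molecule while slow addition suppresses bimolecular paths), the second by the mirror symmetry of ring A, which makes the two ortho OCH3 groups equivalent. Oxonium ylide formation at the methoxy oxygen should be reversible and unproductive because methyl is a poor migrating group.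

Step 9
Reactants: 11 the isoflavanone from step 8
Product: 12 (3R,4RS)-3-[2-(tert-butyldimethylsilyloxy)-4-methoxy-3-(3-methylbut-2-en-1-yl)phenyl]-5-methoxy-7-[tri(propan-2-yl)silyloxy]-3,4-dihydro-2H-chromen-4-ol
Conditions: NaBH4, CeCl3·7H2O, MeOH–THF, −40 to 0 °C
Reagents that add atoms: none
Why: Luche reduction is a fast, weakly basic 1,2-reduction that should outrun enolization, so C3 is kept; the C4 configuration does not matter because C4 becomes CH2.

Step 10
Reactants: 12 the isoflavan-4-ol from step 9
Product: 13 tert-butyl{3-methoxy-6-[(3R)-5-methoxy-7-[tri(propan-2-yl)silyloxy]-3,4-dihydro-2H-chromen-3-yl]-2-(3-methylbut-2-en-1-yl)phenoxy}dimethylsilane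
Conditions: Et3SiH (10 equiv), CF3CO2H (2 equiv), CH2Cl2, −40 °C, high dilution
Reagents that add atoms: none
Why: Ionic hydrogenation (Kursanov–Parnes type): the 2,4,6-trioxygenated benzylic cation forms with weak acid at low temperature and should be trapped by the excess silane faster than it loses the C3 proton or attacks another arene, so C3 is retained and the prenyl alkene is not protonated.

Step 11
Reactants: 13 the bis-silyl isoflavan from step 10
Product: 14 (3R)-3-[2-hydroxy-4-methoxy-3-(3-methylbut-2-en-1-yl)phenyl]-5-methoxy-3,4-dihydro-2H-chromen-7-ol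
Conditions: Bu4NF, AcOH, THF, 0 °C to rt
Reagents that add atoms: none
Why: Fluoride-mediated cleavage of both aryl silyl ethers; acetic acid buffering protects the electron-rich phenoxides.

Step 12
Reactants: 14 the bis-phenol from step 11
Product: 16 (3R)-7-hydroxy-3-[2-hydroxy-4-methoxy-3-(3-methylbut-2-en-1-yl)phenyl]-5-methoxy-3,4-dihydro-2H-chromene-8-carbaldehyde, via hydroxymethyl phenol 15 (not isolated)
Conditions: MgCl2, Et3N, (CH2O)n, MeCN, reflux
Reagents that add atoms: paraformaldehyde (as formaldehyde) C=O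
Why: Magnesium-mediated ortho-formylation (Casnati–Skattebøl type), in which the magnesium 7-phenoxide delivers formaldehyde to an ortho carbon and a second formaldehyde oxidizes the benzylic alkoxide by hydride transfer; ring B cannot react because both ortho positions of its 2'-OH are substituted, and on ring A C8 (next to the tied-back ring oxygen) should be preferred over C6 (shielded by the in-plane methyl of the 5-OMe group).

**Compound list**
1 | 2-bromo-5-methoxyphenol | COc1ccc(Br)c(O)c1 | starting material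
2 | 3-chloro-3-methylbut-1-yne | CC(C)(Cl)C#C | starting material
3 | 1-bromo-4-methoxy-2-[(2-methylbut-3-yn-2-yl)oxy]benzene | COc1ccc(Br)c(OC(C)(C)C#C)c1 | intermediate
4 | 1-bromo-4-methoxy-2-[(2-methylbut-3-en-2-yl)oxy]benzene | COc1ccc(Br)c(OC(C)(C)C=C)c1 | intermediate
5 | 6-bromo-3-methoxy-2-(3-methylbut-2-en-1-yl)phenol | COc1ccc(Br)c(O)c1CC=C(C)C | intermediate
6 | [6-bromo-3-methoxy-2-(3-methylbut-2-en-1-yl)phenoxy](tert-butyl)dimethylsilane | COc1ccc(Br)c(O[Si](C)(C)C(C)(C)C)c1CC=C(C)C | intermediate
7 | 1-(4-hydroxy-2,6-dimethoxyphenyl)ethan-1-one | CC(=O)c1c(OC)cc(O)cc1OC | starting material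
8 | 1-{2,6-dimethoxy-4-[tri(propan-2-yl)silyloxy]phenyl}ethan-1-one | CC(=O)c1c(OC)cc(O[Si](C(C)C)(C(C)C)C(C)C)cc1OC | intermediate
9 | 2-[2-(tert-butyldimethylsilyloxy)-4-methoxy-3-(3-methylbut-2-en-1-yl)phenyl]-1-{2,6-dimethoxy-4-[tri(propan-2-yl)silyloxy]phenyl}ethan-1-one | COc1cc(O[Si](C(C)C)(C(C)C)C(C)C)cc(OC)c1C(=O)Cc1ccc(OC)c(CC=C(C)C)c1O[Si](C)(C)C(C)(C)C | intermediate
10 | 2-[2-(tert-butyldimethylsilyloxy)-4-methoxy-3-(3-methylbut-2-en-1-yl)phenyl]-2-diazo-1-{2,6-dimethoxy-4-[tri(propan-2-yl)silyloxy]phenyl}ethan-1-one | COc1cc(O[Si](C(C)C)(C(C)C)C(C)C)cc(OC)c1C(=O)C(=[N+]=[N-])c1ccc(OC)c(CC=C(C)C)c1O[Si](C)(C)C(C)(C)C | intermediate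
11 | (3R)-3-[2-(tert-butyldimethylsilyloxy)-4-methoxy-3-(3-methylbut-2-en-1-yl)phenyl]-5-methoxy-7-[tri(propan-2-yl)silyloxy]-2,3-dihydro-4H-chromen-4-one | COc1ccc([C@@H]2COc3cc(O[Si](C(C)C)(C(C)C)C(C)C)cc(OC)c3C2=O)c(O[Si](C)(C)C(C)(C)C)c1CC=C(C)C | intermediate
12 | (3R,4RS)-3-[2-(tert-butyldimethylsilyloxy)-4-methoxy-3-(3-methylbut-2-en-1-yl)phenyl]-5-methoxy-7-[tri(propan-2-yl)silyloxy]-3,4-dihydro-2H-chromen-4-ol (both C4 epimers) | COc1ccc([C@@H]2COc3cc(O[Si](C(C)C)(C(C)C)C(C)C)cc(OC)c3C2O)c(O[Si](C)(C)C(C)(C)C)c1CC=C(C)C | intermediate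
13 | tert-butyl{3-methoxy-6-[(3R)-5-methoxy-7-[tri(propan-2-yl)silyloxy]-3,4-dihydro-2H-chromen-3-yl]-2-(3-methylbut-2-en-1-yl)phenoxy}dimethylsilane | COc1ccc([C@@H]2COc3cc(O[Si](C(C)C)(C(C)C)C(C)C)cc(OC)c3C2)c(O[Si](C)(C)C(C)(C)C)c1CC=C(C)C | intermediate
14 | (3R)-3-[2-hydroxy-4-methoxy-3-(3-methylbut-2-en-1-yl)phenyl]-5-methoxy-3,4-dihydro-2H-chromen-7-ol | COc1ccc([C@@H]2COc3cc(O)cc(OC)c3C2)c(O)c1CC=C(C)C | intermediate
15 | (3R)-8-(hydroxymethyl)-3-[2-hydroxy-4-methoxy-3-(3-methylbut-2-en-1-yl)phenyl]-5-methoxy-3,4-dihydro-2H-chromen-7-ol (formed as its magnesium phenoxide) | COc1ccc([C@@H]2COc3c(CO)c(O)cc(OC)c3C2)c(O)c1CC=C(C)C | intermediate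
16 | (3R)-7-hydroxy-3-[2-hydroxy-4-methoxy-3-(3-methylbut-2-en-1-yl)phenyl]-5-methoxy-3,4-dihydro-2H-chromene-8-carbaldehyde | COc1ccc([C@@H]2COc3c(C=O)c(O)cc(OC)c3C2)c(O)c1CC=C(C)C | target

**Step count and risks**
Total steps: 12. Longest linear sequence: 11 steps (steps 1, 2, 3, 4, 6, 7, 8, 9, 10, 11, 12).

Steps most likely to fail:

1. Step 8. The carbenoid may be diverted before it inserts (methyl transfer or rearrangement from the oxonium ylide, bimolecular reaction at the prenyl group, carbene dimerization), or enantioface control may be insufficient. Fallback, setting out from 9 and returning at 12: chelation-controlled cleavage of one of the two equivalent ortho methyl ethers with MgI2·OEt2 (toluene, 80 °C) should give the 2-hydroxy deoxybenzoin F1. O-Formylation with acetic formic anhydride/pyridine gives the aryl formate F2. Its ketone enolate (NaH, THF, then acidic work-up) attacks the formate carbon in an intramolecular Claisen-type acylation (Baker–Venkataraman-like), which again makes the C2–C3 bond and, after loss of water, gives the isoflavone F3. Asymmetric transfer hydrogenation of F3 with RuCl(p-cymene)[TsDPEN] (the enantiomer that leads to 3R), HCO2H/Et3N, reduces C2=C3 and then C4=O with dynamic kinetic resolution at C3, giving the cis-(3R) epimer of 12, from which step 10 follows.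

2. Step 10. The C3 configuration may erode through reversible loss of the C3 proton from the C4 cation, and the cation may alkylate a second electron-rich ring A or the acid may protonate the prenyl alkene. Fallback, setting out from 12 and returning at 13: acylation with 1,1'-thiocarbonyldiimidazole (DMAP, THF, reflux) gives the thiocarbonylimidazolide F4, and Barton–McCombie reduction (Bu3SnH, AIBN, toluene, 80 °C) removes the C4 oxygen through a benzylic radical that cannot scramble C3.

3. Step 12. Formylation may show poor regioselectivity between C8 and C6, or over-formylation of the very electron-rich ring A. Fallback, setting out from 13 and returning at 16: bromination with NBS (CH2Cl2, −78 °C), a small electrophile with precedent for C8 selectivity in 5,7-di-O-substituted flavans, gives the 8-bromide F5. Bromine–lithium exchange (t-BuLi, THF, −78 °C) and immediate DMF quench give the 8-carbaldehyde bis-silyl ether F6, and Bu4NF/AcOH desilylation gives 16.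

Further compounds
F1 | step 8 | 2-[2-(tert-butyldimethylsilyloxy)-4-methoxy-3-(3-methylbut-2-en-1-yl)phenyl]-1-{2-hydroxy-6-methoxy-4-[tri(propan-2-yl)silyloxy]phenyl}ethan-1-one | COc1cc(O[Si](C(C)C)(C(C)C)C(C)C)cc(O)c1C(=O)Cc1ccc(OC)c(CC=C(C)C)c1O[Si](C)(C)C(C)(C)C
F2 | step 8 | 2-{[2-(tert-butyldimethylsilyloxy)-4-methoxy-3-(3-methylbut-2-en-1-yl)phenyl]acetyl}-3-methoxy-5-[tri(propan-2-yl)silyloxy]phenyl formate | COc1cc(O[Si](C(C)C)(C(C)C)C(C)C)cc(OC=O)c1C(=O)Cc1ccc(OC)c(CC=C(C)C)c1O[Si](C)(C)C(C)(C)C
F3 | step 8 | 3-[2-(tert-butyldimethylsilyloxy)-4-methoxy-3-(3-methylbut-2-en-1-yl)phenyl]-5-methoxy-7-[tri(propan-2-yl)silyloxy]-4H-chromen-4-one | COc1ccc(-c2coc3cc(O[Si](C(C)C)(C(C)C)C(C)C)cc(OC)c3c2=O)c(O[Si](C)(C)C(C)(C)C)c1CC=C(C)C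
F4 | step 10 | O-{(3R,4RS)-3-[2-(tert-butyldimethylsilyloxy)-4-methoxy-3-(3-methylbut-2-en-1-yl)phenyl]-5-methoxy-7-[tri(propan-2-yl)silyloxy]-3,4-dihydro-2H-chromen-4-yl} 1H-imidazole-1-carbothioate | COc1ccc([C@@H]2COc3cc(O[Si](C(C)C)(C(C)C)C(C)C)cc(OC)c3C2OC(=S)n4ccnc4)c(O[Si](C)(C)C(C)(C)C)c1CC=C(C)C
F5 | step 12 | {6-[(3R)-8-bromo-5-methoxy-7-[tri(propan-2-yl)silyloxy]-3,4-dihydro-2H-chromen-3-yl]-3-methoxy-2-(3-methylbut-2-en-1-yl)phenoxy}(tert-butyl)dimethylsilane | COc1ccc([C@@H]2COc3c(Br)c(O[Si](C(C)C)(C(C)C)C(C)C)cc(OC)c3C2)c(O[Si](C)(C)C(C)(C)C)c1CC=C(C)C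
F6 | step 12 | (3R)-3-[2-(tert-butyldimethylsilyloxy)-4-methoxy-3-(3-methylbut-2-en-1-yl)phenyl]-5-methoxy-7-[tri(propan-2-yl)silyloxy]-3,4-dihydro-2H-chromene-8-carbaldehyde | COc1ccc([C@@H]2COc3c(C=O)c(O[Si](C(C)C)(C(C)C)C(C)C)cc(OC)c3C2)c(O[Si](C)(C)C(C)(C)C)c1CC=C(C)C
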